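The numbers in the tables were computed with made-up constants, and the scatter is random.

Oak got 0.0100 M more nucleophile than cedar and by 120 s stood 3.3 percentage points higher in product, so the nucleophile charge is where to look.

| flask | electrophile | nucleophile | remark | time |
|---|---|---|---|---|
| cedar | 0.10 M | 0.15 M | run made earlier |  |
| oak | 0.10 M | 0.16 M | run made earlier |  |
| alpha | 0.10 M | 0.140 M |  | 2.0 min |
| theta | 0.10 M | 0.110 M |  | 2.0 min |

| run | time / s | electrophile / % | product / % |
|---|---|---|---|
| cedar | 25.0 | 53.8 | 45.6 |
| cedar | 50.0 | 45.9 | 52.3 |
| cedar | 80.0 | 41.8 | 55.7 |
| cedar | 90.0 | 42.3 | 57.5 |
| cedar | 120 | 39.4 | 61.0 |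
| oak | 25.0 | 52.4 | 48.0 |
| oak | 50.0 | 43.6 | 55.7 |
| oak | 80.0 | 40.1 | 59.5 |
| oak | 90.0 | 38.4 | 61.1 |
| oak | 120 | 35.6 | 64.3 |

(readings scatter by 1 percentage point)

- the analysis behind the earlier runs scatters by 1 percentage point, standard deviation
- reactions considered so far: electrophile + nucleophile <-> acid set free + product; nucleophile + acid set free <-> protonated nucleophile; nucleophile <-> dormant form

* part of the electrophile that has reacted at the end, alpha
* part of the electrophile that has reacted at the end, theta
* what raising the concentration of nucleophile from its lowest to its highest value here does to the part of the electrophile that has reacted (changes below 5 percentage points count as none) (it falls / no change / it rises)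

Electrophile and nucleophile give product and set acid free, a second nucleophile can catch that acid as protonated nucleophile, and nucleophile can also pass into the dormant form. Count free nucleophile and dormant form together as one pool, divide the rate at which this pool goes by the rate at which electrophile goes, and time drops out: with the acid caught, the quotient is two. So c(nucleophile)/(2 c(electrophile)) is a ceiling, the part of the electrophile that the nucleophile can pay for: 75.0% in cedar, 80.0% in oak. At this cost the nucleophile is the limiting reagent.

Product at 120 s, which is the asked time, over the ceiling gives 81.3% for cedar and 80.4% for oak, a gap within the scatter of 1 point. One number serves both runs, so I take their mean, 80.9%, the share of the ceiling reached by that time, the fill. With ceilings of 70.0% for alpha and 55.0% for theta, my reckoning gives 56.6% and 44.5%.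

The forecast says 57.5% (54.5% to 60%) for alpha and 46.5% (42% to 51%) for theta, and its answer on the trend is "it rises", holding that “Each electrophile reacted costs about two nucleophiles”. Its theta stands above mine.

The flask gives 57.0% for alpha and 46.0% for theta, and the answer on the trend is "it rises", by 11 points.

    electrophile + nucleophile ⇌ acid set free + product (K = 0.391, k = 1.19 M⁻¹ s⁻¹)
    nucleophile + acid set free ⇌ protonated nucleophile, settled at all times (K = 29900 M⁻¹)
    nucleophile ⇌ dormant form (K = 6.10, k = 0.157 s⁻¹)

Alpha reaches 81.4% of its ceiling and theta 83.6%, close to the fill of 80.9%. A neighbour of theta with 0.17 M of electrophile has a ceiling of 32.4%, so the fill gives 26.2%, and that flask gives 29.3%. The forecast's trend leans on the association of nucleophile and acid set free, the largest single effect on the gap: with it taken away both ways, the trend reads no change, the gap between alpha and theta falling below the margin of 5 points, from 11 points to 2.5 points.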